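**Retrosynthetic overview**
1. Methyl sarcoate 24 comes from carbinol 23 by oxidation at C3, and 23 comes from the open-chain aldehyde 22 by closing the C13–C14 bond; the 14-membered carbocycle is the only ring of the target and is formed in the last step but one.
2. Enabling feature: the ring CH2 C14 lies between the C13 ketone and C1 of the C1=C2 enoate. The ester on C1 makes C14 an acrylate β-carbon and places C13=O and the ester C=O 1,4 to each other, and C2 leads on to oxygenated C3. The unit C14–C1(CO2Me)=C2–C3–O is therefore what an SN2' opening of a 2-(oxiran-2-yl)acrylate by a C13 acyl anion leaves behind.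
3. Precursor 22 carries the C13 aldehyde (polarity reversed by a carbene catalyst) and a temporary C2–C3 oxirane on a C1=C14 acrylate; the oxirane is made from the C3 enal and the sulfonium ylide of methyl 2-(bromomethyl)acrylate.
4. Chain: C10–C13 from (R)-4-isopropylbutanolide 14 (Evans alkylation sets C12); C3–C9 from geraniol through (Z)-vinyl iodide 7 (sets C8=C9); the two are joined at C9–C10 by vinyllithium addition to the lactone.
5. Ring order: temporary oxirane (step 11), then the 14-membered ring with cleavage of the oxirane (step 13).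

Key step: step 13

Remark on numbering: the target ring is numbered C1 (bears CO2Me), C2, C3 (ketone), C4=C5 (methyl on C5), C6, C7, C8=C9 (methyl on C9), C10 (ketone), C11, C12 (isopropyl), C13 (ketone), C14 (CH2); the same numbers are used for the open-chain precursors.
Assumption: the oxirane carbons C2 and C3 of 21 and 22 and the carbinol C3 of 23 are carried as stereoisomer mixtures, because both carbons are sp2 in 24; their SMILES leave these centres open.

**Step 1**
Reactants: 1 geraniol
Product: 2 tert-butyl{[(2E)-3,7-dimethylocta-2,6-dien-1-yl]oxy}dimethylsilane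
Conditions: TBSCl, imidazole, DMF, 20 °C
Reagents that add atoms: tert-butyldimethylsilyl chloride, CC(C)(C)[Si](C)(C)Cl
Why: Standard imidazole-promoted silylation of the primary allylic alcohol, which protects it for the later organolithium steps.

**Step 2**
Reactants: 2 geranyl silyl ether
Product: 3 tert-butyl{[(2E)-5-(3,3-dimethyloxiran-2-yl)-3-methylpent-2-en-1-yl]oxy}dimethylsilane (racemic)
Conditions: mCPBA, NaHCO3, CH2Cl2, −20 → 0 °C
Reagents that add atoms: 3-chloroperbenzoic acid, OOC(=O)c1cccc(Cl)c1
Why: Prilezhaev epoxidation, in which the distal trisubstituted alkene is more electron-rich than the 2,3-alkene (deactivated by the allylic silyloxy group), so mono-epoxidation should occur at the terminal double bond.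

**Step 3**
Reactants: 3 epoxide
Product: 4 (4E)-6-[(tert-butyldimethylsilyl)oxy]-4-methylhex-4-enal
Conditions: H5IO6, THF–H2O, 0 °C
Reagents that add atoms: none
Why: Periodic acid opens the oxirane to the glycol and cleaves it in the same flask (Malaprade-type cleavage), which should give the aldehyde and acetone and leave the E-alkene and the silyl ether intact.

**Step 4**
Reactants: 4 aldehyde; 5 ethyltriphenylphosphonium iodide
Product: 7 tert-butyl{[(2E,6Z)-7-iodo-3-methylocta-2,6-dien-1-yl]oxy}dimethylsilane, via (1-iodoethyl)triphenylphosphonium iodide 6 (not isolated)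
Conditions: 5, n-BuLi, THF, 20 °C; I2, −78 °C; NaN(SiMe3)2, −20 °C; then 4, −78 → 20 °C
Reagents that add atoms: iodine, II
Why: Stork–Zhao-type Wittig olefination with the α-iodo ylide Ph3P=C(I)CH3, which under kinetic control should give the (Z)-2-iodoalkene with iodine cis to the chain, the geometry that becomes the Z C8=C9 enone.

**Step 5**
Reactants: 8 (4R)-4-benzyl-1,3-oxazolidin-2-one; 9 3-methylbutanoyl chloride
Product: 10 (4R)-4-benzyl-3-(3-methylbutanoyl)-1,3-oxazolidin-2-one
Conditions: n-BuLi, THF, −78 °C; then 9
Reagents that add atoms: none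
Why: N-Acylation of the lithiated oxazolidinone with the acid chloride.

**Step 6**
Reactants: 10 acyl oxazolidinone; 11 tert-butyl bromoacetate
Product: 12 tert-butyl (3R)-3-{[(4R)-4-benzyl-2-oxo-1,3-oxazolidin-3-yl]carbonyl}-4-methylpentanoate
Conditions: NaN(SiMe3)2, THF, −78 °C; then 11
Reagents that add atoms: none
Why: Evans alkylation, in which the chelated (Z)-sodium enolate is attacked on the face away from the benzyl group, so the (R)-auxiliary should set the (R) centre that becomes C12.

**Step 7**
Reactants: 12 alkylated imide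
Product: 14 (4R)-4-(propan-2-yl)oxolan-2-one, via tert-butyl (3R)-3-(hydroxymethyl)-4-methylpentanoate 13 (not isolated)
Conditions: LiBH4, H2O (1 equiv), Et2O, 0 °C; then TsOH·H2O (cat.), toluene, 80 °C
Reagents that add atoms: none
Why: LiBH4 reduces the imide carbonyl in preference to the tert-butyl ester and frees the auxiliary, and acid then closes the γ-lactone with loss of isobutene, without touching the stereocentre.

**Step 8**
Reactants: 7 (Z)-vinyl iodide; 14 lactone
Product: 16 (2R,5Z,9E)-11-[(tert-butyldimethylsilyl)oxy]-1-hydroxy-5,9-dimethyl-2-(propan-2-yl)undeca-5,9-dien-4-one, via (2E,6E)-8-[(tert-butyldimethylsilyl)oxy]-6-methylocta-2,6-dien-2-yllithium 15 (not isolated)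
Conditions: t-BuLi (2.1 equiv), Et2O, −78 °C; then 14, −78 °C; H2O
Reagents that add atoms: none
Why: Iodine–lithium exchange with retention of alkene geometry followed by acyl substitution on the lactone; the lithium lactolate is stable at −78 °C, so a single addition is expected, and it opens to the γ-hydroxy (Z)-enone on work-up.

**Step 9**
Reactants: 16 silyl ether
Product: 17 (2R,5Z,9E)-1,11-dihydroxy-5,9-dimethyl-2-(propan-2-yl)undeca-5,9-dien-4-one
Conditions: Bu4NF, AcOH, THF, 0 → 20 °C
Reagents that add atoms: none
Why: Fluoride cleavage of the primary silyl ether, buffered with acetic acid so that the enolisable (Z)-enone is not exposed to base.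

**Step 10**
Reactants: 17 diol
Product: 18 (2E,6Z,10R)-10-(hydroxymethyl)-3,7,11-trimethyl-8-oxododeca-2,6-dienal
Conditions: MnO2, CH2Cl2, 20 °C
Reagents that add atoms: none
Why: MnO2 oxidises only allylic alcohols, so the C3 alcohol should give the (E)-enal while the saturated C13 alcohol remains.

**Step 11**
Reactants: 18 enal; 19 methyl 2-(bromomethyl)prop-2-enoate
Product: 21 methyl 2-{3-[(1E,5Z,9R)-9-(hydroxymethyl)-2,6,10-trimethyl-7-oxoundeca-1,5-dien-1-yl]oxiran-2-yl}prop-2-enoate, via 1-[2-(methoxycarbonyl)prop-2-en-1-yl]thiolan-1-ium bromide 20 (not isolated)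
Conditions: 19, tetrahydrothiophene, MeCN, 20 °C; then 18, Cs2CO3, 0 → 20 °C
Reagents that add atoms: none
Why: Corey–Chaykovsky-type epoxidation with a stabilised allylic sulfonium ylide, whose sulfur-bearing carbon adds 1,2 to the β,β-disubstituted enal before the betaine closes to the mainly trans oxirane; the two new oxirane centres are not controlled because both are lost later.

**Step 12**
Reactants: 21 hydroxy vinyl oxirane
Product: 22 methyl 2-{3-[(1E,5Z,9R)-9-formyl-2,6,10-trimethyl-7-oxoundeca-1,5-dien-1-yl]oxiran-2-yl}prop-2-enoate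
Conditions: Dess–Martin periodinane, pyridine, CH2Cl2, 0 °C
Reagents that add atoms: none
Why: Dess–Martin oxidation of the primary alcohol under pyridine buffering, mild enough for the vinyl oxirane and for the stereocentre next to the new aldehyde.

**Step 13**
Reactants: 22 aldehyde
Product: 23 methyl (1E,4E,8Z,12R)-3-hydroxy-5,9-dimethyl-10,13-dioxo-12-(propan-2-yl)cyclotetradeca-1,4,8-triene-1-carboxylate
Conditions: 3-benzyl-5-(2-hydroxyethyl)-4-methylthiazolium chloride (30 mol %), Et3N (30 mol %), 1,4-dioxane, 60 °C, 22 added by syringe pump to 2 mM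
Reagents that add atoms: none
Why: Proposed new method: the thiazol-2-ylidene adds to the C13 aldehyde to give a Breslow intermediate (acyl anion equivalent) that attacks the unsubstituted acrylate terminus C14, the ester enolate formed at C1 opens the adjacent oxirane by E1cB (overall an acyl-anion SN2' reaction), and proton transfer to the C3 alkoxide with loss of the carbene releases the C13 ketone, so the step is an isomerisation without by-product. The closest known reactions are the thiazolium-catalysed Stetter addition of aliphatic aldehydes to acrylates (intramolecular for five- and six-membered rings) and the conjugate addition–elimination of soft nucleophiles to Morita–Baylis–Hillman-type acceptors. The 14-membered ring closes by a 14-endo-trig conjugate addition, and the temporary oxirane is cleaved in the same operation. No new stereocentre is formed (C3 keeps its oxirane configuration, C12 is not involved); the new C1=C2 geometry is set in the elimination, where C3 should turn away from the ester as is usual for SN2' reactions on such acceptors, and the other isomer would show itself by lactonising onto the ester. The step needs chemoselectivity for C14 over the C8=C9–C10 enone and integrity of C12 next to the aldehyde: the enone is α,β-disubstituted and could be reached only in a 6-endo mode, which Stetter chemistry tolerates poorly, whereas the acrylate terminus is unhindered and its addition is made irreversible by release of oxirane strain; sub-stoichiometric Et3N and slow addition at high dilution should limit enolisation and intermolecular benzoin or Stetter reactions.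

**Step 14**
Reactants: 23 macrocyclic carbinol
Product: 24 methyl sarcoate, methyl (1E,4E,8Z,12R)-5,9-dimethyl-3,10,13-trioxo-12-(propan-2-yl)cyclotetradeca-1,4,8-triene-1-carboxylate
Conditions: Dess–Martin periodinane, pyridine, CH2Cl2, 0 → 20 °C
Reagents that add atoms: none
Why: Dess–Martin oxidation of the doubly allylic C3 carbinol to the cross-conjugated dienone, in which both C3 epimers converge and no stereocentre or alkene geometry is touched.

**Compound list**
1 | geraniol | CC(C)=CCC/C(C)=C/CO | starting material
2 | tert-butyl{[(2E)-3,7-dimethylocta-2,6-dien-1-yl]oxy}dimethylsilane | CC(C)=CCC/C(C)=C/CO[Si](C)(C)C(C)(C)C | intermediate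
3 | tert-butyl{[(2E)-5-(3,3-dimethyloxiran-2-yl)-3-methylpent-2-en-1-yl]oxy}dimethylsilane (racemic) | CC1(C)OC1CC/C(C)=C/CO[Si](C)(C)C(C)(C)C | intermediate
4 | (4E)-6-[(tert-butyldimethylsilyl)oxy]-4-methylhex-4-enal | O=CCC/C(C)=C/CO[Si](C)(C)C(C)(C)C | intermediate
5 | ethyltriphenylphosphonium iodide | CC[P+](c1ccccc1)(c1ccccc1)c1ccccc1.[I-] | starting material
6 | (1-iodoethyl)triphenylphosphonium iodide | CC(I)[P+](c1ccccc1)(c1ccccc1)c1ccccc1.[I-] | intermediate (not isolated)
7 | tert-butyl{[(2E,6Z)-7-iodo-3-methylocta-2,6-dien-1-yl]oxy}dimethylsilane | C/C(I)=C/CC/C(C)=C/CO[Si](C)(C)C(C)(C)C | intermediate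
8 | (4R)-4-benzyl-1,3-oxazolidin-2-one | O=C1N[C@H](Cc2ccccc2)CO1 | starting material
9 | 3-methylbutanoyl chloride | CC(C)CC(=O)Cl | starting material
10 | (4R)-4-benzyl-3-(3-methylbutanoyl)-1,3-oxazolidin-2-one | CC(C)CC(=O)N1[C@H](Cc2ccccc2)COC1=O | intermediate
11 | tert-butyl bromoacetate | CC(C)(C)OC(=O)CBr | starting material
12 | tert-butyl (3R)-3-{[(4R)-4-benzyl-2-oxo-1,3-oxazolidin-3-yl]carbonyl}-4-methylpentanoate | CC(C)[C@@H](CC(=O)OC(C)(C)C)C(=O)N1[C@H](Cc2ccccc2)COC1=O | intermediate
13 | tert-butyl (3R)-3-(hydroxymethyl)-4-methylpentanoate | CC(C)[C@@H](CC(=O)OC(C)(C)C)CO | intermediate (not isolated)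
14 | (4R)-4-(propan-2-yl)oxolan-2-one | O=C1C[C@H](C(C)C)CO1 | intermediate
15 | (2E,6E)-8-[(tert-butyldimethylsilyl)oxy]-6-methylocta-2,6-dien-2-yllithium (lithium cis to C4, geometry of 7 retained) | [Li]/C(C)=C\CC/C(C)=C/CO[Si](C)(C)C(C)(C)C | intermediate (not isolated)
16 | (2R,5Z,9E)-11-[(tert-butyldimethylsilyl)oxy]-1-hydroxy-5,9-dimethyl-2-(propan-2-yl)undeca-5,9-dien-4-one | OC[C@@H](C(C)C)CC(=O)/C(C)=C\CC/C(C)=C/CO[Si](C)(C)C(C)(C)C | intermediate
17 | (2R,5Z,9E)-1,11-dihydroxy-5,9-dimethyl-2-(propan-2-yl)undeca-5,9-dien-4-one | OC[C@@H](C(C)C)CC(=O)/C(C)=C\CC/C(C)=C/CO | intermediate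
18 | (2E,6Z,10R)-10-(hydroxymethyl)-3,7,11-trimethyl-8-oxododeca-2,6-dienal | OC[C@@H](C(C)C)CC(=O)/C(C)=C\CC/C(C)=C/C=O | intermediate
19 | methyl 2-(bromomethyl)prop-2-enoate | COC(=O)C(=C)CBr | starting material
20 | 1-[2-(methoxycarbonyl)prop-2-en-1-yl]thiolan-1-ium bromide | COC(=O)C(=C)C[S+]1CCCC1.[Br-] | intermediate (not isolated)
21 | methyl 2-{3-[(1E,5Z,9R)-9-(hydroxymethyl)-2,6,10-trimethyl-7-oxoundeca-1,5-dien-1-yl]oxiran-2-yl}prop-2-enoate (oxirane mainly trans, both oxirane configurations) | COC(=O)C(=C)C1OC1/C=C(\C)CC/C=C(/C)C(=O)C[C@H](C(C)C)CO | intermediate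
22 | methyl 2-{3-[(1E,5Z,9R)-9-formyl-2,6,10-trimethyl-7-oxoundeca-1,5-dien-1-yl]oxiran-2-yl}prop-2-enoate (oxirane mixture as in 21) | COC(=O)C(=C)C1OC1/C=C(\C)CC/C=C(/C)C(=O)C[C@H](C(C)C)C=O | intermediate
23 | methyl (1E,4E,8Z,12R)-3-hydroxy-5,9-dimethyl-10,13-dioxo-12-(propan-2-yl)cyclotetradeca-1,4,8-triene-1-carboxylate (C3 epimers) | COC(=O)/C1=C/C(O)/C=C(\C)CC/C=C(/C)C(=O)C[C@H](C(C)C)C(=O)C1 | intermediate
24 | methyl sarcoate, methyl (1E,4E,8Z,12R)-5,9-dimethyl-3,10,13-trioxo-12-(propan-2-yl)cyclotetradeca-1,4,8-triene-1-carboxylate | COC(=O)/C1=C/C(=O)/C=C(\C)CC/C=C(/C)C(=O)C[C@H](C(C)C)C(=O)C1 | target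

**Step count**
Total: 14 steps. Longest linear sequence: 11 steps (geraniol 1 to 24 through steps 1–4 and 8–14).

**Steps most likely to fail**

Step 13 (proposed new method). The carbene-catalysed ring closure may fail in several ways:
- the Breslow addition to an α-branched acrylate may be too slow at high dilution;
- the carbene may attack the acrylate itself and rearrange the vinyl oxirane;
- the aldehyde may enolise, with epimerisation at C12;
- base may move the new C1=C2 double bond into conjugation with the C13 ketone;
- oligomers may form.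

The fallback uses known chemistry, sets out from alcohol 21 and comes back at 23. The alcohol is converted into the methanesulfonate F1 (MsCl, Et3N, CH2Cl2, 0 °C), then into the iodide F2 (NaI, acetone, 20 °C), then into the primary nitro compound F3 (AgNO2, Et2O, 0 °C, Victor Meyer reaction). F3 is cyclised in a Tsuji–Trost reaction (Pd2(dba)3·CHCl3 as source of zerovalent palladium, P(O-i-Pr)3, THF, 40 °C, high dilution). The palladium ionises the vinyl oxirane to a π-allylpalladium alkoxide, the alkoxide deprotonates the nitroalkane, and the nitronate attacks the distal allyl terminus C14. This should give the nitro macrocycle F4 with the same C13–C14 bond and the free C3 hydroxyl. A Nef reaction (NaOMe, MeOH, −20 °C; then aqueous TiCl3, NH4OAc) then turns the C13 nitro carbon into the ketone of 23.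

Step 11. The ylide may condense with its own sulfonium salt faster than it adds to the hindered β,β-disubstituted enal, or may react through its γ-carbon. The fallback replaces ylide chemistry by a halohydrin route; it sets out from enal 18 and bromide 19 and comes back at 21. Bromide 19 is brominated to methyl 2,3-dibromo-2-(bromomethyl)propanoate F5 (Br2, CH2Cl2) and dehydrobrominated to methyl (2Z)-3-bromo-2-(bromomethyl)prop-2-enoate F6 (Et3N). A Barbier reaction of F6 with 18 and indium metal in THF–H2O should give the bromohydrin F7; the γ-bromoallylindium species is expected to bond through its bromine-bearing carbon, as 1,3-dibromopropene does. K2CO3 in MeCN then closes F7 to oxirane 21.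

Step 4. The iodo-olefination may proceed with low conversion, loss of iodine from the ylide, or erosion of the Z geometry. The fallback builds the same geometry by cross-coupling; it sets out from aldehyde 4 and comes back at vinyllithium 15, and so at 16. A Corey–Fuchs reaction (CBr4, PPh3, CH2Cl2, 0 °C) gives the 1,1-dibromoalkene F8. A trans-selective Negishi monomethylation (Me2Zn, PdCl2(DPEphos) cat., THF) should replace only the bromine trans to the chain and leave the (Z)-vinyl bromide F9. Bromine–lithium exchange (t-BuLi, Et2O, −78 °C) then gives 15.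

Further compounds
F1 | step 13 | methyl 2-{3-[(1E,5Z,9R)-9-{[(methanesulfonyl)oxy]methyl}-2,6,10-trimethyl-7-oxoundeca-1,5-dien-1-yl]oxiran-2-yl}prop-2-enoate | COC(=O)C(=C)C1OC1/C=C(\C)CC/C=C(/C)C(=O)C[C@H](C(C)C)COS(C)(=O)=O
F2 | step 13 | methyl 2-{3-[(1E,5Z,9R)-9-(iodomethyl)-2,6,10-trimethyl-7-oxoundeca-1,5-dien-1-yl]oxiran-2-yl}prop-2-enoate | COC(=O)C(=C)C1OC1/C=C(\C)CC/C=C(/C)C(=O)C[C@H](C(C)C)CI
F3 | step 13 | methyl 2-{3-[(1E,5Z,9R)-2,6,10-trimethyl-9-(nitromethyl)-7-oxoundeca-1,5-dien-1-yl]oxiran-2-yl}prop-2-enoate | COC(=O)C(=C)C1OC1/C=C(\C)CC/C=C(/C)C(=O)C[C@H](C(C)C)C[N+](=O)[O-]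
F4 | step 13 | methyl (1E,4E,8Z,12R)-3-hydroxy-5,9-dimethyl-13-nitro-10-oxo-12-(propan-2-yl)cyclotetradeca-1,4,8-triene-1-carboxylate | COC(=O)/C1=C/C(O)/C=C(\C)CC/C=C(/C)C(=O)C[C@H](C(C)C)C([N+](=O)[O-])C1
F5 | step 11 | methyl 2,3-dibromo-2-(bromomethyl)propanoate | COC(=O)C(Br)(CBr)CBr
F6 | step 11 | methyl (2Z)-3-bromo-2-(bromomethyl)prop-2-enoate | COC(=O)/C(CBr)=C/Br
F7 | step 11 | methyl (5E,9Z,13R)-3-bromo-4-hydroxy-13-(hydroxymethyl)-6,10,14-trimethyl-2-methylidene-11-oxopentadeca-5,9-dienoate | COC(=O)C(=C)C(Br)C(O)/C=C(\C)CC/C=C(/C)C(=O)C[C@H](C(C)C)CO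
F8 | step 4 | tert-butyl{[(2E)-7,7-dibromo-3-methylhepta-2,6-dien-1-yl]oxy}dimethylsilane | BrC(Br)=CCC/C(C)=C/CO[Si](C)(C)C(C)(C)C
F9 | step 4 | tert-butyl{[(2E,6Z)-7-bromo-3-methylocta-2,6-dien-1-yl]oxy}dimethylsilane | C/C(Br)=C/CC/C(C)=C/CO[Si](C)(C)C(C)(C)C
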